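**Assumption:** the target has no stereocentres, so "single enantiomer" is taken to mean the single geometric isomer shown: (Z) side-chain alkene and (E) enone.

## Retrosynthetic overview
1. Target ⇒ removal of two phenolic allyl ethers (Pd(0)) and one tertiary triethylsilyl ether (fluoride). Deprotections are non-acidic because acid would close the side chain onto the ortho phenol to give a 2,2-dimethylchromene.
2. (E)-enone ⇒ Claisen–Schmidt condensation of a fully substituted 2-hydroxyacetophenone with 4-(allyloxy)benzaldehyde.
3. Aryl–(Z)-alkenyl bond at C3' ⇒ proposed new Bi(V)-mediated, OH-directed ortho C–H alkenylation of the 4'-O-allyl acetophenone with a (Z)-alkenylboronate, with retention of geometry.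
4. (Z)-alkenylboronate ⇒ Rh-catalysed trans-hydroboration of silyl-protected 2-methyl-3-butyn-2-ol; this sets the Z geometry.
5. No rings are formed: both benzene rings are bought, as 2',4'-dihydroxy-6'-methoxyacetophenone and 4-(allyloxy)benzaldehyde.

## Route

**Step 1**
Reactants: 1, 2-methylbut-3-yn-2-ol; 2, chlorotriethylsilane
Product: 3, triethyl[(2-methylbut-3-yn-2-yl)oxy]silane
Conditions: TESCl (1.2 equiv), imidazole, DMAP (cat.), DMF, rt
Reagents that add atoms: chlorotriethylsilane (2), CC[Si](Cl)(CC)CC
Why: Standard silylation of a tertiary propargylic alcohol; the silyl ether masks the OH for the hydroboration and keeps it from chelating bismuth in step 4.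

**Step 2**
Reactants: 3 (1.2 equiv); 4, pinacolborane
Product: 5, (Z)-triethyl{[2-methyl-4-(4,4,5,5-tetramethyl-1,3,2-dioxaborolan-2-yl)but-3-en-2-yl]oxy}silane
Conditions: [Rh(cod)Cl]2 (1.5 mol%), P(i-Pr)3 (6 mol%), Et3N, HBpin, cyclohexane, rt
Reagents that add atoms: pinacolborane (4), [H]B1OC(C)(C)C(C)(C)O1
Why: Rh-catalysed trans-hydroboration of a terminal alkyne through a Rh-vinylidene gives net anti addition of H–B, so the (Z)-1-alkenylboronate is formed and the Z geometry is set here.

**Step 3**
Reactants: 6, 1-(2,4-dihydroxy-6-methoxyphenyl)ethan-1-one (2',4'-dihydroxy-6'-methoxyacetophenone); 7, allyl bromide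
Product: 8, 1-[4-(allyloxy)-2-hydroxy-6-methoxyphenyl]ethan-1-one
Conditions: allyl bromide (1.05 equiv), K2CO3 (1.1 equiv), acetone, reflux
Reagents that add atoms: allyl bromide (7), C=CCBr
Why: Williamson etherification is selective for the more acidic 4-OH because the 2-OH is hydrogen-bonded to the ketone; this leaves a single free phenol to direct step 4.

**Step 4 (proposed new transformation)**
Reactants: 8; 5
Product: 9, 1-{4-(allyloxy)-2-hydroxy-6-methoxy-3-[(Z)-3-methyl-3-(triethylsilyloxy)but-1-en-1-yl]phenyl}ethan-1-one
Conditions: (i) sulfone-bridged diaryl bismacycle tosylate (10-tosyloxy-phenothiabismine 5,5-dioxide, 1.1 equiv), 5 (1.2 equiv), K2CO3, PhMe/H2O, 60 °C; (ii) mCPBA (1.1 equiv), 0 °C→rt, 5 min; (iii) 8 (1.0 equiv), DBU (1.2 equiv), PhMe, rt, dark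
Reagents that add atoms: none beyond reactant 5 (alkenyl donor), CC[Si](CC)(CC)OC(C)(C)/C=C\B1OC(C)(C)C(C)(C)O1; the bismacycle and mCPBA leave no atoms in the product
Why: Proposed new method: Bi(V)-mediated, phenol-directed ortho C–H (Z)-alkenylation. B-to-Bi transmetalation puts the alkenyl group on Bi(III), mCPBA oxidises it to Bi(V), and the phenoxide of 8 binds Bi through its only free OH. Ligand coupling through a five-membered transition state delivers the alkenyl carbon to the only free ortho carbon (C3; the other ortho carbon bears the acetyl), and tautomerisation restores the arene. The sp2 carbon migrates with retention, so Z is preserved. The bridged backbone aryls do not transfer, and the OTES group prevents the side-chain oxygen from tying the alkenyl into a non-transferable Bi–O chelate. The closest known reaction type is Bi(V) ortho-arylation of phenols with arylboronic-acid-derived bismacycles (Barton-type ligand coupling).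

**Step 5**
Reactants: 9; 10, 4-(allyloxy)benzaldehyde (1.2 equiv)
Product: 11, (E)-1-{4-(allyloxy)-2-hydroxy-6-methoxy-3-[(Z)-3-methyl-3-(triethylsilyloxy)but-1-en-1-yl]phenyl}-3-[4-(allyloxy)phenyl]prop-2-en-1-one
Conditions: KOH (50% aq., 10 equiv), EtOH, rt, 24–48 h; quench into cold aq. NH4Cl (pH ≈ 7)
Reagents that add atoms: none beyond reactant 10, O=Cc1ccc(OCC=C)cc1
Why: Claisen–Schmidt aldol condensation; E1cB dehydration gives the thermodynamic (E)-enone, and 2'-hydroxy-4',6'-dialkoxy chalcones are isolated as the chalcone under these conditions. The allyl ethers, tertiary TES ether and Z-alkene are base-stable.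

**Step 6**
Reactants: 11
Product: 12, (E)-1-{4-(allyloxy)-2-hydroxy-3-[(Z)-3-hydroxy-3-methylbut-1-en-1-yl]-6-methoxyphenyl}-3-[4-(allyloxy)phenyl]prop-2-en-1-one
Conditions: TBAF (1.5 equiv), THF, 0 °C→rt; pH 7 buffer work-up
Reagents that add atoms: none
Why: Fluoride-mediated Si–O cleavage frees the tertiary alcohol without acid, so there is no ionisation to the chromene and no change to either alkene.

**Step 7**
Reactants: 12
Product: 13, (E)-1-{2,4-dihydroxy-3-[(Z)-3-hydroxy-3-methylbut-1-en-1-yl]-6-methoxyphenyl}-3-(4-hydroxyphenyl)prop-2-en-1-one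
Conditions: Pd(PPh3)4 (5 mol%), morpholine (10 equiv), THF, rt, dark; pH 7 buffer work-up, Et3N-deactivated silica or C18
Reagents that add atoms: none
Why: Tsuji–Trost deallylation: Pd(0) ionises both aryl allyl ethers and morpholine traps the π-allyl. The conditions are near-neutral, so the tertiary allylic alcohol is not ionised and the 2'-OH chalcone is not pushed to the flavanone.

## Compound list
1 | 2-methylbut-3-yn-2-ol | CC(C)(O)C#C | starting material
2 | chlorotriethylsilane | CC[Si](Cl)(CC)CC | starting material
3 | triethyl[(2-methylbut-3-yn-2-yl)oxy]silane | CC[Si](CC)(CC)OC(C)(C)C#C | intermediate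
4 | pinacolborane | [H]B1OC(C)(C)C(C)(C)O1 | starting material
5 | (Z)-triethyl{[2-methyl-4-(pinacolboryl)but-3-en-2-yl]oxy}silane | CC[Si](CC)(CC)OC(C)(C)/C=C\B1OC(C)(C)C(C)(C)O1 | intermediate
6 | 1-(2,4-dihydroxy-6-methoxyphenyl)ethan-1-one | CC(=O)c1c(O)cc(O)cc1OC | starting material
7 | allyl bromide | C=CCBr | starting material
8 | 1-[4-(allyloxy)-2-hydroxy-6-methoxyphenyl]ethan-1-one | CC(=O)c1c(O)cc(OCC=C)cc1OC | intermediate
9 | 1-{4-(allyloxy)-2-hydroxy-6-methoxy-3-[(Z)-3-methyl-3-(triethylsilyloxy)but-1-enyl]phenyl}ethan-1-one | CC(=O)c1c(OC)cc(OCC=C)c(/C=C\C(C)(C)O[Si](CC)(CC)CC)c1O | intermediate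
10 | 4-(allyloxy)benzaldehyde | O=Cc1ccc(OCC=C)cc1 | starting material
11 | bis-O-allyl, O-TES protected derivative of the target | COc1cc(OCC=C)c(/C=C\C(C)(C)O[Si](CC)(CC)CC)c(O)c1C(=O)/C=C/c1ccc(OCC=C)cc1 | intermediate
12 | 4,4'-di-O-allyl derivative of the target | COc1cc(OCC=C)c(/C=C\C(C)(C)O)c(O)c1C(=O)/C=C/c1ccc(OCC=C)cc1 | intermediate
13 | (E)-1-{2,4-dihydroxy-3-[(Z)-3-hydroxy-3-methylbut-1-en-1-yl]-6-methoxyphenyl}-3-(4-hydroxyphenyl)prop-2-en-1-one | COc1cc(O)c(/C=C\C(C)(C)O)c(O)c1C(=O)/C=C/c1ccc(O)cc1 | target

## Summary
Total steps: 7. Longest linear sequence: 6 (steps 1 → 2 → 4 → 5 → 6 → 7).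

Steps most likely to fail:
1. **Step 4 (proposed Bi(V) C–H alkenylation).** Risks are sluggish B-to-Bi transfer of the hindered alkenyl–Bpin, reaction at the acyl-bearing ortho carbon or at oxygen, and erosion of Z. Fallback with known chemistry: iodinate 8 ortho to the free OH at C3 (BnMe3N·ICl2, NaHCO3, CH2Cl2/MeOH), then run a stereoretentive Suzuki–Miyaura coupling with 5 (Pd(dppf)Cl2, K3PO4, THF/H2O, 50 °C) to reach 9.
2. **Step 2 (trans-hydroboration of a hindered propargylic ether).** Risks are low conversion or E/Z mixtures. Fallback: make the alkynyl–Bpin from 3 (n-BuLi, then i-PrOBpin, then HCl·Et2O) and cis-reduce it by hydrozirconation with Cp2Zr(H)Cl followed by water, which also gives the (Z)-alkenyl–Bpin 5.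
3. **Step 7 (final deallylation).** Risks are flavanone formation from the free 2',4'-dihydroxy chalcone under amine base, C-allylation of the electron-rich ring, and chromene formation on work-up. Fallback: change the order and the protecting-group class. Build the chalcone first from 6 and 4-hydroxybenzaldehyde with MOM ethers (acid removal is harmless before the side chain exists), silylate the 4- and 4'-OH with TBSCl, install the side chain at C3' last (step 4 or its fallback), and finish with a single buffered fluoride deprotection (TBAF/AcOH).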